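The data were computed on assumed constants; scatter was added.

A stirred vessel under a constant pressure of L takes up J, in the earlier runs by a steady feed, and two new flasks are to be compared: gamma, fed the same way, and theta, with everything in from the start.

| flask | J | L | remark | time |
|---|---|---|---|---|
| north-east | 0.032 M (fed, over 15 min) | 12 mM (held) | run made earlier; the fed solution adds 1.0 times the starting volume |  |
| west | 0.16 M (fed, over 15 min) | 12 mM (held) | run made earlier; the fed solution adds 1.0 times the starting volume |  |
| gamma | 0.20 M (fed, over 15 min) | 12 mM (held) | the fed solution adds 1.0 times the starting volume | 40 min |
| theta | 0.060 M | 12 mM | everything together at the start, the whole solution of J included, so that from the start the volume is larger by 1.0 times the starting volume | 40 min |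

| run | time / min | Z / % |
|---|---|---|
| north-east | 1.50 | 0 |
| north-east | 2.50 | 0 |
| north-east | 4.00 | 4 |
| north-east | 8.00 | 0 |
| north-east | 12.0 | 8 |
| north-east | 20.0 | 15 |
| west | 1.33 | 0 |
| west | 4.00 | 0 |
| west | 8.00 | 3 |
| west | 10.0 | 3 |
| west | 15.0 | 12 |
| west | 20.0 | 16 |

(standard deviation of a reading: 1.5 percentage points)

- charges are per starting volume, the dose included; the dosed solution carries all of it
- what was read earlier has a scatter of 1.5 percentage points, one standard deviation
- percentages count the whole charge, also what has not yet gone in

1. the flask that ends with the higher amount of Z, in percent of the J charged, or "neither" when 2 percentage points or less lies between them (gamma / theta / neither)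
2. final Z, as a percentage of the J charged, in gamma
3. final Z, as a percentage of the J charged, in theta

The north-east and west runs differ in charge by a factor of 5.00, yet at 20.0 min they read 15% and 16%. So I take percent Z as independent of charge, with J turning over in a pseudo-first-order way at held L.

I can count turnovers per minute in two ways. The first counts from the feed: at the end of the west feed, J has stood 7.50 min on average and 12% is Z, which gives 0.0160 min⁻¹. The north-east reading at 12.0 min, counted the same way, gives 0.0167 min⁻¹. The second takes the late slope: the west run gains 0.00800 min⁻¹ of the charge, which per J not yet Z is 0.00909 min⁻¹, and the north-east run gives 0.00951 min⁻¹.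

The runs agree within each way, but the second way is lower. The first is an average over the early run and the second is the present rate, so, as far as readings with this scatter allow, I believe the second and read the gap as a fade. The two stretches lie 10.0 min apart, which gives the fade time, the time in which the turnovers per minute fall by a factor e, 17.7 min.

Taking gamma to follow the west run, I sum the fading slope from 20.0 min to 40 min onto the west reading, which adds 8.3 percentage points, so I commit to 24.3% for gamma. Theta's J stands 7.50 min longer on average than gamma's, and at the slope I reckon for 40 min that is worth 1.7 points, less than the margin. So I say 26.0% for theta, and neither.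

The forecast says theta, with 36.5% for gamma and 43% for theta, on the ground that “the reaction is first order in J at fixed L”. The flasks give 22.7% for gamma and 22.9% for theta, so neither.

    L ⇌ G, rate k1*(csat - [G]) (kL = 0.0320 s⁻¹)
    J + G ⇌ Z (K = 110 M⁻¹, k = 0.0320 M⁻¹ s⁻¹)
    G + Z → X (k = 0.0170 M⁻¹ s⁻¹)
    J ⇌ Q (K = 1.90, k = 5.00 × 10⁻⁴ s⁻¹)

In gamma at 40.0 min, J + G and Z relax, by that step alone and both ways together, with a half-life of 6.87 min, short against the 40 min of the run; the fade time read from the earlier runs, 17.7 min, is also shorter than those 40 min. At that moment the forward rate of J to Q is 1.3 times that of J + G to Z, and gamma holds Q at 39.2% beside Z at 22.7%. The fade time, carried to theta at 20.0 min by reckoning theta as the west run 7.50 min later, gives 20.2%. Theta then holds Z at 20.9%.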